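The runs are simulated with made-up constants; noise was put on by code.

Two shares of one flask are asked, both of other capture product in other capture product plus target, one early and one late.

all flasks: gas 1.6 mM (held)
- cedar: substrate 10 mM; second nucleophile 22 mM; capture agent 2 mM; run made earlier
- flask: substrate 20 mM; second nucleophile 22.0 mM; capture agent 2.00 mM; time 25 min

- cedar (time / min: other capture product / %, target / %): 0.500: 6, 6; 1.00: 11, 12; 1.50: 18, 15; 2.00: 23, 21; 2.50: 22, 21

(standard deviation of a reading: 2 percentage points)

- share of other capture product in other capture product plus target at 12 s
- share of other capture product in other capture product plus target at 25 min

- percent here means substrate units held: one self-condensation product counts as two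
- at the start none of first nucleophile is dissolved
- the numbers in the tables scatter by 2 percentage points (one standard deviation)
- steps thought possible: gas <-> first nucleophile; first nucleophile + open intermediate -> target; second nucleophile + open intermediate -> other capture product; open intermediate + capture agent -> trapped intermediate; 2 substrate -> self-condensation product; substrate -> open intermediate

The last cedar reading shows other capture product at 22% and target at 21%, with a scatter of 2 percentage points, so open intermediate was being shared about evenly. But dissolved first nucleophile is refilled from the gas up to 1.6 mM, while second nucleophile D is spent as it captures. With first nucleophile taken as steady, D therefore falls with the target formed, P, as ln(D₀/D) = P/K, where D₀ is the charge. That cedar reading gives K = 19.9 mM, and this capture level, the amount of second nucleophile at which both captures run equally fast, is a selectivity factor times dissolved first nucleophile. Assuming the flask repeats the cedar percentage of target, P = 4.20 mM, so second nucleophile loses 4.18 mM and the late share reckoned here is 49.9%; K gives no figure for the early share. The forecast gave 70% and 56%, holding that the “final share should be a little above 50%”. The flask gives 68.1% at 12 s and 45.8% at 25 min.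

    gas ⇌ first nucleophile, rate k1*(csat - [first nucleophile]) (kL = 0.0680 s⁻¹)
    first nucleophile + open intermediate → target (k = 110 M⁻¹ s⁻¹)
    second nucleophile + open intermediate → other capture product (k = 5.60 M⁻¹ s⁻¹)
    open intermediate + capture agent → trapped intermediate (k = 3.50 M⁻¹ s⁻¹)
    2 substrate → self-condensation product (k = 0.200 M⁻¹ s⁻¹)
    substrate → open intermediate (k = 0.00550 s⁻¹)

At 25 min the flask holds target at 32.6% of the substrate charged and second nucleophile at 75.0% of its charge, which makes K = 22.6 mM, and at 1.50 min open intermediate in the flask was going 1.2 times as fast to target as to other capture product. A neighbour flask, charged with 13 mM of second nucleophile, ends at 25 min with a share of 33.8%, target at 39.5% of the substrate charged and second nucleophile at 69.0% of its own charge, so its K is 21.3 mM.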